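**Retrosynthetic overview**

1. Target 17 ← tris-MOM ether 16 (deprotection last). 16 ← acyclic aldehyde 13, via its N-tosylhydrazone 14, by closing the cyclopentane bond C3–C4 (ring numbered C1 aryl-bearing, C2 CMe2, C3 CH2, C4 CH-isopropenyl, C5 CH2) in a cobalt-metalloradical 1,5-C–H alkylation. An aldehyde carbon and an unfunctionalised allylic CH2 are joined.
2. Enabling feature: the C4–H bonds are allylic to the isopropenyl group and lie exactly five atoms from C3, while C2 is quaternary (gem-dimethyl, no hydrogen). A carbene radical at C3 therefore has one weak C–H within reach and no 1,2-shift path.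
3. 13 ← lactone 7 (LiAlH4 opening, MOM ether, ortho-lithiation/benzoylation, oxidation). 7 ← 5 by double methylation. 5 ← coumarin 2 + Grignard reagent 4 by copper-catalysed asymmetric conjugate addition, which sets C1.
4. Rings: the phloroglucinol ring and a temporary lactone ring come with coumarin 1 (lactone opened in step 4). The phenyl ring comes with amide 10. The cyclopentane is the only ring made, in step 9.

Key step: step 9

Assumption: in the two catalyst-controlled steps (2 and 9) the antipode of the chiral ligand that delivers the configuration drawn is used; which antipode this is has to be fixed in a first pair of runs.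

**Route**

Step 1
Reactants: 1 5,7-dihydroxycoumarin
Product: 2 5,7-bis(methoxymethoxy)-2H-chromen-2-one
Conditions: MOMCl, iPr2NEt, DMF, 0 °C to rt
Reagents that add atoms: chloromethyl methyl ether, COCCl
Why: Williamson-type MOM ether formation on two acidic phenols should give a coumarin that tolerates the organometallic steps that follow.

Step 2
Reactants: 2 5,7-bis(methoxymethoxy)-2H-chromen-2-one; 3 4-bromo-2-methylbut-1-ene
Product: 5 (4R)-5,7-bis(methoxymethoxy)-4-(3-methylbut-3-en-1-yl)chroman-2-one, via Grignard reagent 4 (not isolated)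
Conditions: 3, Mg, Et2O, rt; then 2, CuBr·SMe2 (5 mol%), (R)-1-[(Sp)-2-(dicyclohexylphosphino)ferrocenyl]ethyldiphenylphosphine or its antipode (6 mol%), CH2Cl2, −78 °C; aq NH4Cl
Reagents that add atoms: none
Why: Copper-catalysed asymmetric conjugate addition of a Grignard reagent to a coumarin (Josiphos-type ligand on monovalent copper) should deliver the alkyl group to one face of C4 and so set the stereocenter (4R) that becomes ring C1, with 1,2-addition suppressed at −78 °C.

Step 3
Reactants: 5 (4R)-5,7-bis(methoxymethoxy)-4-(3-methylbut-3-en-1-yl)chroman-2-one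
Product: 7 (4S)-5,7-bis(methoxymethoxy)-3,3-dimethyl-4-(3-methylbut-3-en-1-yl)chroman-2-one, via trans-3-methyl lactone 6 (not isolated)
Conditions: LDA (1.1 equiv), THF, −78 °C; MeI; then LDA (1.3 equiv), −78 °C; MeI, −78 to −30 °C
Reagents that add atoms: iodomethane, CI
Why: Twofold lactone enolate alkylation at C3, the only acidic position, should build the quaternary carbon; the first methyl enters trans to the C4 chain, the second erases that centre, and C4 (β to the carbonyl) is not touched (the descriptor changes from R to S only through priorities).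

Step 4
Reactants: 7 (4S)-5,7-bis(methoxymethoxy)-3,3-dimethyl-4-(3-methylbut-3-en-1-yl)chroman-2-one
Product: 8 2-[(3R)-1-hydroxy-2,2,6-trimethylhept-6-en-3-yl]-3,5-bis(methoxymethoxy)phenol
Conditions: LiAlH4, THF, 0 °C; Rochelle salt work-up
Reagents that add atoms: none
Why: Hydride reduction of the aryl lactone should open the temporary ring to the phenol and the neopentyl primary alcohol, leaving the alkene and MOM ethers intact.

Step 5
Reactants: 8 2-[(3R)-1-hydroxy-2,2,6-trimethylhept-6-en-3-yl]-3,5-bis(methoxymethoxy)phenol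
Product: 9 (3R)-2,2,6-trimethyl-3-[2,4,6-tris(methoxymethoxy)phenyl]hept-6-en-1-ol
Conditions: NaH (1.05 equiv), THF/DMF, 0 °C; MOMCl (1.1 equiv)
Reagents that add atoms: chloromethyl methyl ether, COCCl
Why: Chemoselective O-alkylation should occur because one equivalent of NaH ionises only the phenol, which is far more acidic than the hindered neopentyl alcohol; the third MOM ether makes the two free ring positions equivalent.

Step 6
Reactants: 9 (3R)-2,2,6-trimethyl-3-[2,4,6-tris(methoxymethoxy)phenyl]hept-6-en-1-ol; 10 N-methoxy-N-methylbenzamide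
Product: 12 {3-[(3R)-1-hydroxy-2,2,6-trimethylhept-6-en-3-yl]-2,4,6-tris(methoxymethoxy)phenyl}(phenyl)methanone, via dilithio species 11 (not isolated)
Conditions: n-BuLi (2.2 equiv), THF, 0 °C; then 10, −78 °C to rt; aq NH4Cl
Reagents that add atoms: none
Why: Directed ortho-metalation followed by Weinreb ketone synthesis should install the benzoyl group: the first equivalent of n-BuLi forms the alkoxide, the second lithiates either of the two equivalent positions flanked by two MOM ethers, and the chelated tetrahedral adduct prevents over-addition.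

Step 7
Reactants: 12 {3-[(3R)-1-hydroxy-2,2,6-trimethylhept-6-en-3-yl]-2,4,6-tris(methoxymethoxy)phenyl}(phenyl)methanone
Product: 13 (3S)-3-[3-benzoyl-2,4,6-tris(methoxymethoxy)phenyl]-2,2,6-trimethylhept-6-enal
Conditions: Dess–Martin periodinane, NaHCO3, CH2Cl2, 0 °C to rt
Reagents that add atoms: none
Why: Dess–Martin oxidation of the primary alcohol should give an aldehyde that cannot enolise or epimerise (quaternary α-carbon); the descriptor changes to S only through priorities.

Step 8
Reactants: 13 (3S)-3-[3-benzoyl-2,4,6-tris(methoxymethoxy)phenyl]-2,2,6-trimethylhept-6-enal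
Product: 14 N'-[(1E,3R)-3-[3-benzoyl-2,4,6-tris(methoxymethoxy)phenyl]-2,2,6-trimethylhept-6-en-1-ylidene]-4-methylbenzenesulfonohydrazide
Conditions: TsNHNH2, MeOH, rt
Reagents that add atoms: 4-methylbenzenesulfonohydrazide, NNS(=O)(=O)c1ccc(C)cc1
Why: Hydrazone condensation should take place only at the aliphatic aldehyde, since the di-ortho-alkoxy benzophenone carbonyl is too hindered and deactivated to condense.

Step 9
Reactants: 14 N'-[(1E,3R)-3-[3-benzoyl-2,4,6-tris(methoxymethoxy)phenyl]-2,2,6-trimethylhept-6-en-1-ylidene]-4-methylbenzenesulfonohydrazide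
Product: 16 {3-[(1R,4R)-2,2-dimethyl-4-(prop-1-en-2-yl)cyclopentyl]-2,4,6-tris(methoxymethoxy)phenyl}(phenyl)methanone, via diazoalkane 15 (not isolated)
Conditions: [Co(3,5-DitBu-ChenPhyrin)] = cobalt 5,15-bis[2,6-bis(2,2-dimethylcyclopropanecarboxamido)phenyl]-10,20-bis(3,5-di-tert-butylphenyl)porphyrinate (divalent cobalt; 2–5 mol%, whichever antipode gives the 4R ring), Cs2CO3 (2 equiv), 1,4-dioxane, 50 °C
Reagents that add atoms: none
Why: Cs2CO3 converts 14 into diazoalkane 15 (Bamford–Stevens), which the divalent cobalt porphyrin takes up with loss of N2 as a cobalt-bound alkyl radical at the future ring C3; this radical abstracts one allylic hydrogen from the future C4 through a six-membered transition state (1,5-hydrogen atom transfer), and the allyl radical then displaces cobalt from C3, forming the C3–C4 bond and returning divalent cobalt. The closest known reaction type is the cobalt-porphyrin metalloradical 1,5-C–H alkylation with alkyl diazomethanes generated from aldehyde N-tosylhydrazones, used to close five-membered rings at allylic and benzylic C–H bonds. The cyclopentane closes in the 5-exo-tet mode (radical substitution at the cobalt-bound carbon), whereas attack through the far allyl terminus would need a seven-membered ring. The new stereocenter C4 is set in the hydrogen-abstraction/ring-closing pair inside the chiral amide-lined pocket of the porphyrin (catalyst control), with the resident C1 centre as a second element, and C1 itself is not touched. The step needs C–H alkylation to win over 1,2-shift, cyclopropanation of the 1,1-disubstituted alkene and ylide formation at the ether oxygens: the quaternary C2 removes every β-hydrogen and adds a Thorpe–Ingold push, the two allylic hydrogens are the only hydrogens five atoms from the radical carbon and are among the weakest C–H bonds present, and the radical (not electrophilic carbene) character of the intermediate disfavours ylides. The step also needs the trans (4R) ring over the cis ring, and this is the one selectivity the substrate alone does not secure; it rests on the choice of catalyst antipode.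

Step 10
Reactants: 16 {3-[(1R,4R)-2,2-dimethyl-4-(prop-1-en-2-yl)cyclopentyl]-2,4,6-tris(methoxymethoxy)phenyl}(phenyl)methanone
Product: 17 {3-[(1R,4R)-2,2-dimethyl-4-(prop-1-en-2-yl)cyclopentyl]-2,4,6-trihydroxyphenyl}(phenyl)methanone
Conditions: HCl (1.25 M in MeOH), 0 °C to rt
Reagents that add atoms: none
Why: Acid-catalysed acetal exchange with methanol should cleave the three aryl MOM ethers, all ortho or para to the benzoyl group, under dilute acid at low temperature; the 1,1-disubstituted alkene should persist because no phenol can reach it across the trans ring.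

**Compound list**

1 | 5,7-dihydroxycoumarin | O=C1C=Cc2c(O)cc(O)cc2O1 | starting material
2 | 5,7-bis(methoxymethoxy)-2H-chromen-2-one | O=C1C=Cc2c(OCOC)cc(OCOC)cc2O1 | intermediate
3 | 4-bromo-2-methylbut-1-ene | C=C(C)CCBr | starting material
4 | (3-methylbut-3-en-1-yl)magnesium bromide | C=C(C)CC[Mg]Br | intermediate
5 | (4R)-5,7-bis(methoxymethoxy)-4-(3-methylbut-3-en-1-yl)chroman-2-one | C=C(C)CC[C@@H]1CC(=O)Oc2cc(OCOC)cc(OCOC)c21 | intermediate
6 | (3R,4R)-5,7-bis(methoxymethoxy)-3-methyl-4-(3-methylbut-3-en-1-yl)chroman-2-one (trans) | C=C(C)CC[C@@H]1[C@@H](C)C(=O)Oc2cc(OCOC)cc(OCOC)c21 | intermediate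
7 | (4S)-5,7-bis(methoxymethoxy)-3,3-dimethyl-4-(3-methylbut-3-en-1-yl)chroman-2-one | C=C(C)CC[C@@H]1C(C)(C)C(=O)Oc2cc(OCOC)cc(OCOC)c21 | intermediate
8 | 2-[(3R)-1-hydroxy-2,2,6-trimethylhept-6-en-3-yl]-3,5-bis(methoxymethoxy)phenol | C=C(C)CC[C@@H](c1c(O)cc(OCOC)cc1OCOC)C(C)(C)CO | intermediate
9 | (3R)-2,2,6-trimethyl-3-[2,4,6-tris(methoxymethoxy)phenyl]hept-6-en-1-ol | C=C(C)CC[C@@H](c1c(OCOC)cc(OCOC)cc1OCOC)C(C)(C)CO | intermediate
10 | N-methoxy-N-methylbenzamide | CON(C)C(=O)c1ccccc1 | starting material
11 | dilithio species of 9 (lithium alkoxide, aryllithium between two MOM ethers) | C=C(C)CC[C@@H](c1c(OCOC)cc(OCOC)c([Li])c1OCOC)C(C)(C)CO[Li] | intermediate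
12 | {3-[(3R)-1-hydroxy-2,2,6-trimethylhept-6-en-3-yl]-2,4,6-tris(methoxymethoxy)phenyl}(phenyl)methanone | C=C(C)CC[C@@H](c1c(OCOC)cc(OCOC)c(C(=O)c2ccccc2)c1OCOC)C(C)(C)CO | intermediate
13 | (3S)-3-[3-benzoyl-2,4,6-tris(methoxymethoxy)phenyl]-2,2,6-trimethylhept-6-enal | C=C(C)CC[C@@H](c1c(OCOC)cc(OCOC)c(C(=O)c2ccccc2)c1OCOC)C(C)(C)C=O | intermediate
14 | N'-[(1E,3R)-3-[3-benzoyl-2,4,6-tris(methoxymethoxy)phenyl]-2,2,6-trimethylhept-6-en-1-ylidene]-4-methylbenzenesulfonohydrazide | C=C(C)CC[C@@H](c1c(OCOC)cc(OCOC)c(C(=O)c2ccccc2)c1OCOC)C(C)(C)/C=N/NS(=O)(=O)c1ccc(C)cc1 | intermediate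
15 | {3-[(3R)-1-diazo-2,2,6-trimethylhept-6-en-3-yl]-2,4,6-tris(methoxymethoxy)phenyl}(phenyl)methanone | C=C(C)CC[C@@H](c1c(OCOC)cc(OCOC)c(C(=O)c2ccccc2)c1OCOC)C(C)(C)C=[N+]=[N-] | intermediate
16 | {3-[(1R,4R)-2,2-dimethyl-4-(prop-1-en-2-yl)cyclopentyl]-2,4,6-tris(methoxymethoxy)phenyl}(phenyl)methanone | C=C(C)[C@@H]1C[C@@H](c2c(OCOC)cc(OCOC)c(C(=O)c3ccccc3)c2OCOC)C(C)(C)C1 | intermediate
17 | {3-[(1R,4R)-2,2-dimethyl-4-(prop-1-en-2-yl)cyclopentyl]-2,4,6-trihydroxyphenyl}(phenyl)methanone (CNP0143418.1) | C=C(C)[C@@H]1C[C@@H](c2c(O)cc(O)c(C(=O)c3ccccc3)c2O)C(C)(C)C1 | target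

**Step count**

Total step count: 10. Longest linear sequence: 10 steps (1 to 17).

**Steps most likely to fail, with fallbacks**

Step 9. Two processes may go wrong. The facial selectivity in the ring-closing radical substitution may be poor if the resident C1 centre opposes the catalyst, giving the cis ring. The cobalt-bound radical may also add to the 1,1-disubstituted alkene (cyclopropanation) instead of abstracting hydrogen. The fallback sets out from 13 and comes back at 16, closing the same C3–C4 bond by carbonyl chemistry. The isopropenyl group of 13 is cleaved (OsO4 cat., NaIO4, 2,6-lutidine, dioxane/H2O) to the keto aldehyde (3S)-3-[3-benzoyl-2,4,6-tris(methoxymethoxy)phenyl]-2,2-dimethyl-6-oxoheptanal F1. Intramolecular aldol condensation (KOH, MeOH, rt) of the internal ketone enolate onto the non-enolisable aldehyde should give {3-[(1R)-4-acetyl-2,2-dimethylcyclopent-3-en-1-yl]-2,4,6-tris(methoxymethoxy)phenyl}(phenyl)methanone F2. Conjugate reduction with [(Ph3P)CuH]6 (toluene, rt) and equilibration of the epimerisable acetyl centre (NaOMe, MeOH) should give, after separation and recycling of the cis epimer through the same equilibration, {3-[(1R,4R)-4-acetyl-2,2-dimethylcyclopentyl]-2,4,6-tris(methoxymethoxy)phenyl}(phenyl)methanone F3. Wittig methylenation (Ph3P=CH2, THF, 0 °C), to which the hindered benzophenone carbonyl should be inert, then gives 16.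

Step 2. Enantiofacial control may be lost, or 1,2-addition may compete, because the peri MOM ether at C5 crowds C4 and can chelate magnesium. The fallback sets out from 2 and comes back at 5, setting the centre by hydride delivery instead of alkyl delivery. Ligand-free copper-catalysed addition of Grignard reagent 4 (CuBr·SMe2 10 mol%, TMSCl, THF, −40 °C) should give racemic 5,7-bis(methoxymethoxy)-4-(3-methylbut-3-en-1-yl)chroman-2-one F4. Dehydrogenation (DDQ, 1,4-dioxane, reflux) should give 5,7-bis(methoxymethoxy)-4-(3-methylbut-3-en-1-yl)-2H-chromen-2-one F5. Copper hydride-catalysed asymmetric conjugate reduction of this 4-substituted coumarin (Cu(OAc)2·H2O, (R)- or (S)-DTBM-SEGPHOS, polymethylhydrosiloxane, t-BuOH, toluene, rt), which does not touch the isolated alkene, should give 5.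

Step 3. The aryl ester enolate may fragment to a ketene and phenoxide, and the second methylation may stall beside the congested C4. The fallback sets out from 5 and comes back at 9, using an ordinary alkyl ester enolate. Lactone 5 is opened with LiOH (THF/H2O) and the dry dilithium phenoxide carboxylate, which cannot re-close, is alkylated twice with MOMCl (DMF, 0 °C) to give methoxymethyl (3R)-6-methyl-3-[2,4,6-tris(methoxymethoxy)phenyl]hept-6-enoate F6. Two rounds of LDA/MeI (THF, −78 °C) should give methoxymethyl (3S)-2,2,6-trimethyl-3-[2,4,6-tris(methoxymethoxy)phenyl]hept-6-enoate F7. LiAlH4 (THF, 0 °C) then gives 9 directly, so that steps 4 and 5 are not needed.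

**Further compounds**

F1 | step 9 | (3S)-3-[3-benzoyl-2,4,6-tris(methoxymethoxy)phenyl]-2,2-dimethyl-6-oxoheptanal | CC(=O)CC[C@@H](c1c(OCOC)cc(OCOC)c(C(=O)c2ccccc2)c1OCOC)C(C)(C)C=O
F2 | step 9 | {3-[(1R)-4-acetyl-2,2-dimethylcyclopent-3-en-1-yl]-2,4,6-tris(methoxymethoxy)phenyl}(phenyl)methanone | CC(=O)C1=CC(C)(C)[C@H](c2c(OCOC)cc(OCOC)c(C(=O)c3ccccc3)c2OCOC)C1
F3 | step 9 | {3-[(1R,4R)-4-acetyl-2,2-dimethylcyclopentyl]-2,4,6-tris(methoxymethoxy)phenyl}(phenyl)methanone | CC(=O)[C@@H]1C[C@@H](c2c(OCOC)cc(OCOC)c(C(=O)c3ccccc3)c2OCOC)C(C)(C)C1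
F4 | step 2 | racemic 5,7-bis(methoxymethoxy)-4-(3-methylbut-3-en-1-yl)chroman-2-one | C=C(C)CCC1CC(=O)Oc2cc(OCOC)cc(OCOC)c21
F5 | step 2 | 5,7-bis(methoxymethoxy)-4-(3-methylbut-3-en-1-yl)-2H-chromen-2-one | C=C(C)CCC1=CC(=O)Oc2cc(OCOC)cc(OCOC)c21
F6 | step 3 | methoxymethyl (3R)-6-methyl-3-[2,4,6-tris(methoxymethoxy)phenyl]hept-6-enoate | C=C(C)CC[C@@H](c1c(OCOC)cc(OCOC)cc1OCOC)CC(=O)OCOC
F7 | step 3 | methoxymethyl (3S)-2,2,6-trimethyl-3-[2,4,6-tris(methoxymethoxy)phenyl]hept-6-enoate | C=C(C)CC[C@@H](c1c(OCOC)cc(OCOC)cc1OCOC)C(C)(C)C(=O)OCOC
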